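The dihydropyran is closed last, by joining the tertiary oxygen on the quaternary cyclopentane carbon to C10 of an intact dibenzo[b,f]oxepine. A butenolide made from (R)-linalool undergoes an intramolecular [2+2] photocycloaddition; its lactone tether sets all four stereocentres and holds that oxygen and the cyclobutane C7 substituent cis. The lactone carbonyl then becomes C11 of the oxepine (aryllithium addition, McMurry closure). The key step exploits the easily oxidised stilbene-type C10=C11 bond and its C10–H: photoredox oxidation, 6-endo attack of the tertiary alcohol and cobaloxime-mediated loss of H2 give the cyclic enol ether directly. Its precursor is an 11-(hydroxybicycloheptyl)dibenzoxepine.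

Key step: step 11

Assumption: compound 14 is written as the open hydroxy ketone; it should equilibrate with its five-membered lactol, which does not change the chemistry that follows. In the text, C1, C2, C5, C6 and C7 are bicyclo[3.2.0]heptane positions, and C10 and C11 are dibenzo[b,f]oxepine positions.

Step 1
Reactants: 1 (R)-linalool, (3R)-3,7-dimethylocta-1,6-dien-3-ol
Product: 2 (3R)-3-(allyloxy)-3,7-dimethylocta-1,6-diene
Conditions: NaH, allyl bromide, n-Bu4NI (cat.), THF–DMF, 0 °C to rt
Reagents that add atoms: allyl bromide, C=CCBr
Why: Williamson etherification of the tertiary sodium alkoxide with a reactive allylic bromide should give the ether without touching the stereocentre.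

Step 2
Reactants: 2 (3R)-3-(allyloxy)-3,7-dimethylocta-1,6-diene
Product: 3 (2R)-2-methyl-2-(4-methylpent-3-en-1-yl)-2,5-dihydrofuran
Conditions: second-generation Grubbs catalyst RuCl2(=CHPh)(PCy3)(H2IMes) (2 mol%), CH2Cl2, 40 °C
Reagents that add atoms: none
Why: Ring-closing olefin metathesis should start at the unhindered allyl ether terminus and close the five-membered ring onto the neighbouring vinyl group faster than either can engage the trisubstituted prenyl-type alkene.

Step 3
Reactants: 3 (2R)-2-methyl-2-(4-methylpent-3-en-1-yl)-2,5-dihydrofuran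
Product: 4 (5R)-5-methyl-5-(4-methylpent-3-en-1-yl)furan-2(5H)-one
Conditions: pyridinium chlorochromate (C5H5NH)[CrO3Cl], pyridine, CH2Cl2, reflux
Reagents that add atoms: pyridinium chlorochromate, [O-][Cr](=O)(=O)Cl.c1cc[nH+]cc1
Why: Allylic oxidation by hexavalent chromium should select the ring O–CH2 group, which is both allylic and α to oxygen, over the less activated allylic C–H bonds of the side chain, as in the usual metathesis/oxidation route to butenolides.

Step 4
Reactants: 4 (5R)-5-methyl-5-(4-methylpent-3-en-1-yl)furan-2(5H)-one
Product: 5 tricyclic lactone, the γ-lactone of (1R,2R,5S,7R)-2-hydroxy-2,6,6-trimethylbicyclo[3.2.0]heptane-7-carboxylic acid (all ring fusions cis, 2-methyl on the convex face)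
Conditions: hν (300 nm), acetone (solvent and triplet sensitiser), degassed, rt
Reagents that add atoms: none
Why: Sensitised intramolecular enone-type [2+2] photocycloaddition should follow the rule of five (β-carbon to the internal alkene carbon, then α-carbon to CMe2); because the tether hangs from the quaternary C5 of the butenolide, only cis ring fusions are possible, so the (R) centre alone sets C1, C5 and C7.

Step 5
Reactants: 6 2-bromo-5-methoxyphenol
Product: 7 2-bromo-4-iodo-5-methoxyphenol
Conditions: N-iodosuccinimide, TsOH·H2O (cat.), MeCN, 0 °C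
Reagents that add atoms: N-iodosuccinimide, O=C1CCC(=O)N1I
Why: Electrophilic aromatic iodination should go para to the free hydroxyl (and ortho to methoxy), the less hindered of the two doubly activated positions.

Step 6
Reactants: 7 2-bromo-4-iodo-5-methoxyphenol
Product: 8 2-bromo-5-methoxy-4-(3-methylbut-2-en-1-yl)phenol
Conditions: tributyl(3-methylbut-2-en-1-yl)stannane, Pd(PPh3)4 (5 mol%), LiCl, DMF, 80 °C
Reagents that add atoms: tributyl(3-methylbut-2-en-1-yl)stannane, CCCC[Sn](CCCC)(CCCC)CC=C(C)C
Why: Stille cross-coupling should occur only at the C–I bond, into which zerovalent palladium inserts much faster than into the electron-rich C–Br bond, and should deliver the linear prenyl group.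

Step 7
Reactants: 8 2-bromo-5-methoxy-4-(3-methylbut-2-en-1-yl)phenol; 9 2-fluoro-4-methoxybenzaldehyde
Product: 10 2-[2-bromo-5-methoxy-4-(3-methylbut-2-en-1-yl)phenoxy]-4-methoxybenzaldehyde
Conditions: K2CO3, DMF, 110 °C
Reagents that add atoms: none
Why: Nucleophilic aromatic substitution of the fluoride ortho to the formyl group by the phenoxide should give the diaryl ether, the methoxy group being meta to the site of attack and so not deactivating.

Step 8
Reactants: 10 2-[2-bromo-5-methoxy-4-(3-methylbut-2-en-1-yl)phenoxy]-4-methoxybenzaldehyde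
Product: 11 1-bromo-2-[2-(dimethoxymethyl)-5-methoxyphenoxy]-4-methoxy-5-(3-methylbut-2-en-1-yl)benzene
Conditions: HC(OMe)3, MeOH, PPTS (cat.), rt
Reagents that add atoms: trimethyl orthoformate, COC(OC)OC; methanol, CO
Why: Mild acid-catalysed acetalisation should mask the aldehyde against the aryllithium of the next step without affecting the prenyl group.

Step 9
Reactants: 11 1-bromo-2-[2-(dimethoxymethyl)-5-methoxyphenoxy]-4-methoxy-5-(3-methylbut-2-en-1-yl)benzene; 5 tricyclic lactone
Product: 14 2-[2-({(1R,2R,5S,7R)-2-hydroxy-2,6,6-trimethylbicyclo[3.2.0]heptan-7-yl}carbonyl)-5-methoxy-4-(3-methylbut-2-en-1-yl)phenoxy]-4-methoxybenzaldehyde, via aryllithium 12 (not isolated), via acetal-protected hydroxy ketone 13 (not isolated)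
Conditions: n-BuLi, THF, −78 °C; then 5, −78 to −40 °C; then 1 M HCl, THF, rt
Reagents that add atoms: water, O
Why: Bromine–lithium exchange, then acyl addition to the γ-lactone, should stop at the ketone stage because the lithium hemiketal alkoxide persists at low temperature; acetal hydrolysis then frees the aldehyde, and no stereocentre is touched, the C7 acyl group staying endo.

Step 10
Reactants: 14 2-[2-({(1R,2R,5S,7R)-2-hydroxy-2,6,6-trimethylbicyclo[3.2.0]heptan-7-yl}carbonyl)-5-methoxy-4-(3-methylbut-2-en-1-yl)phenoxy]-4-methoxybenzaldehyde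
Product: 15 11-[(1R,2R,5S,7R)-2-hydroxy-2,6,6-trimethylbicyclo[3.2.0]heptan-7-yl]-3,7-dimethoxy-2-(3-methylbut-2-en-1-yl)dibenzo[b,f]oxepine
Conditions: TiCl4, Zn, pyridine, THF, reflux, slow addition of 14 at high dilution
Reagents that add atoms: none
Why: Intramolecular McMurry coupling of the aryl ketone and aryl aldehyde by low-valent titanium should close the seven-membered ring as its cis C10=C11 alkene, the established entry to dibenzo[b,f]oxepines, and the C7 centre is no longer epimerisable afterwards.

Step 11
Reactants: 15 11-[(1R,2R,5S,7R)-2-hydroxy-2,6,6-trimethylbicyclo[3.2.0]heptan-7-yl]-3,7-dimethoxy-2-(3-methylbut-2-en-1-yl)dibenzo[b,f]oxepine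
Product: 16 di-O-methyl ether of the target (pentacyclic enol ether, both phenols as methyl ethers)
Conditions: 9-mesityl-10-methylacridinium perchlorate (5 mol%), Co(dmgH)2(py)Cl (8 mol%), 1,2-dichloroethane, blue LEDs (450 nm), argon, rt
Reagents that add atoms: none
Why: Proposed new method: the excited acridinium should oxidise the most electron-rich π-system of 15, the dialkoxystilbene C10=C11 bond, to its radical cation; the tertiary C2 hydroxyl, held endo and syn to C7 by the earlier lactone tether, attacks C10 in a 6-endo-trig closure, and proton loss leaves the tertiary benzylic radical at C11. The cobaloxime, reduced to divalent cobalt by the acridinyl radical, then removes the C10–H hydrogen atom and releases H2, which regenerates both catalysts and gives the enol ether. The closest known reaction types are the acridinium-catalysed anti-Markovnikov hydroetherification of alkenols and the acridinium/cobaloxime dehydrogenative coupling of aryl alkenes with alcohols to enol ethers, both through the same alkene radical cation; the intramolecular dehydrogenative version on a stilbene with a tertiary alcohol is the new element. Only the dihydropyran ring is closed, by O–C10 bond formation, and no stereocentre is created, since C10 and C11 stay sp2 and the four existing centres are untouched. The step needs chemoselectivity for the stilbene over the prenyl alkene and the anisole rings (its oxidation potential is the lowest), regioselectivity for O–C10 over O–C11 (attack at the less substituted carbon gives the more stable radical and the six-membered ring), and hydrogen loss from C10–H and not from cyclobutane C7–H (conjugated enol ether against a strained alkylidenecyclobutane).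

Step 12
Reactants: 16 di-O-methyl ether of the target
Product: 17 target compound (free bisphenol)
Conditions: NaSEt, DMF, 130 °C; then 1 M HCl, 0 °C
Reagents that add atoms: none
Why: Nucleophilic (SN2) demethylation of the two aryl methyl ethers by ethanethiolate is basic and non-oxidising, so the prenyl group, the enol ether and the cyclobutane should survive where Lewis acids would not.

Compound list
1 | (R)-linalool, (3R)-3,7-dimethylocta-1,6-dien-3-ol | C=C[C@](C)(O)CCC=C(C)C | starting material
2 | (3R)-3-(allyloxy)-3,7-dimethylocta-1,6-diene | C=C[C@](C)(OCC=C)CCC=C(C)C | intermediate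
3 | (2R)-2-methyl-2-(4-methylpent-3-en-1-yl)-2,5-dihydrofuran | C1=C[C@](C)(OC1)CCC=C(C)C | intermediate
4 | (5R)-5-methyl-5-(4-methylpent-3-en-1-yl)furan-2(5H)-one | O=C1C=C[C@](C)(O1)CCC=C(C)C | intermediate
5 | tricyclic lactone: γ-lactone of (1R,2R,5S,7R)-2-hydroxy-2,6,6-trimethylbicyclo[3.2.0]heptane-7-carboxylic acid, all ring fusions cis | O=C1[C@@H]2[C@H]3[C@H](CC[C@@]3(C)O1)C2(C)C | intermediate
6 | 2-bromo-5-methoxyphenol | COc1ccc(Br)c(O)c1 | starting material
7 | 2-bromo-4-iodo-5-methoxyphenol | COc1cc(O)c(Br)cc1I | intermediate
8 | 2-bromo-5-methoxy-4-(3-methylbut-2-en-1-yl)phenol | COc1cc(O)c(Br)cc1CC=C(C)C | intermediate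
9 | 2-fluoro-4-methoxybenzaldehyde | COc1ccc(C=O)c(F)c1 | starting material
10 | 2-[2-bromo-5-methoxy-4-(3-methylbut-2-en-1-yl)phenoxy]-4-methoxybenzaldehyde | COc1ccc(C=O)c(Oc2cc(OC)c(CC=C(C)C)cc2Br)c1 | intermediate
11 | 1-bromo-2-[2-(dimethoxymethyl)-5-methoxyphenoxy]-4-methoxy-5-(3-methylbut-2-en-1-yl)benzene | COc1ccc(C(OC)OC)c(Oc2cc(OC)c(CC=C(C)C)cc2Br)c1 | intermediate
12 | aryllithium from 11 (lithium in place of bromine) | COc1ccc(C(OC)OC)c(Oc2cc(OC)c(CC=C(C)C)cc2[Li])c1 | intermediate
13 | acetal-protected hydroxy ketone (dimethyl acetal of 14) | COc1ccc(C(OC)OC)c(Oc2cc(OC)c(CC=C(C)C)cc2C(=O)[C@@H]3[C@H]4[C@H](CC[C@@]4(C)O)C3(C)C)c1 | intermediate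
14 | 2-[2-({(1R,2R,5S,7R)-2-hydroxy-2,6,6-trimethylbicyclo[3.2.0]heptan-7-yl}carbonyl)-5-methoxy-4-(3-methylbut-2-en-1-yl)phenoxy]-4-methoxybenzaldehyde | COc1ccc(C=O)c(Oc2cc(OC)c(CC=C(C)C)cc2C(=O)[C@@H]3[C@H]4[C@H](CC[C@@]4(C)O)C3(C)C)c1 | intermediate
15 | 11-[(1R,2R,5S,7R)-2-hydroxy-2,6,6-trimethylbicyclo[3.2.0]heptan-7-yl]-3,7-dimethoxy-2-(3-methylbut-2-en-1-yl)dibenzo[b,f]oxepine (hydroxyl and oxepinyl group both endo) | CC(C)=CCc1cc2c(cc1OC)Oc1cc(OC)ccc1C=C2[C@@H]1[C@H]2[C@H](CC[C@@]2(C)O)C1(C)C | intermediate
16 | di-O-methyl ether of the target | CC(C)=CCc1cc2c(cc1OC)Oc1cc(OC)ccc1C1=C2[C@@H]2[C@H]3[C@H](CC[C@@]3(C)O1)C2(C)C | intermediate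
17 | target compound CNP0185814.1 | CC(C)=CCc1cc2c(cc1O)Oc1cc(O)ccc1C1=C2[C@@H]2[C@H]3[C@H](CC[C@@]3(C)O1)C2(C)C | target

Total step count: 12. Longest linear sequence: 8 steps (steps 1 to 4, then 9 to 12; the arene branch, steps 5 to 8, then 9 to 12, is equally long).

Steps most likely to fail

Step 11 (proposed new method). Back electron transfer may outrun addition of the hindered tertiary alcohol to the radical cation, or the more electron-rich enol ether product may be over-oxidised. The fallback uses known chemistry only and sets out from 14. SmI2 in THF with t-BuOH at high dilution should give, by intramolecular ketone–aldehyde pinacol coupling, the 10,11-dihydrodibenzoxepine-10,11-diol F1. Parikh–Doering oxidation (SO3·pyridine, DMSO, i-Pr2NEt) of its secondary benzylic alcohol should give the 11-hydroxy-10-ketone F2. SmI2 in THF–MeOH at −78 °C should cleave the C11–O bond α to the ketone and give the 10-ketone with hydrogen at C11, F3. PPTS in toluene with 4 Å sieves at 60 °C should then cyclodehydrate this δ-hydroxy ketone to the enol ether, and the fallback comes back to the route at 16. The dihydropyran is still the last ring closed.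

Step 10. Intermolecular pinacol coupling of the aldehyde may outrun the crossed intramolecular coupling with the hindered, lactol-masked ketone, and the ketone α-carbon may epimerise on the Lewis-acidic titanium. The fallback sets out from 14: excess Ph3P=CH2 (from Ph3PCH3Br and KOt-Bu, THF, 0 °C to reflux) should methylenate both carbonyl groups to the diene F4. Ring-closing metathesis with the second-generation Hoveyda–Grubbs catalyst in toluene at 80 °C should then close the oxepine with loss of ethene, and the fallback comes back to the route at 15.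

Step 12. Prolonged heating with thiolate may move the prenyl double bond into conjugation or degrade the enol ether on the finished skeleton. The fallback shifts the demethylation to before the ring closure and sets out from 15. NaSEt in DMF at 130 °C should give the bisphenol F5. TBSCl and imidazole in DMF should silylate only the two phenols to give the bis-silyl ether F6. The conditions of step 11 should close the dihydropyran to the bis-silyl ether of the target F7. TBAF in THF at 0 °C then frees the phenols, and the fallback comes back to the route at 17.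

Further compounds
F1 | step 11 | 10,11-dihydro-10,11-diol from pinacol coupling of 14 (mixture at C10 and C11) | CC(C)=CCc1cc2c(cc1OC)Oc1cc(OC)ccc1C(O)C2(O)[C@@H]1[C@H]2[C@H](CC[C@@]2(C)O)C1(C)C
F2 | step 11 | 11-hydroxy-10-ketone (mixture at C11) | CC(C)=CCc1cc2c(cc1OC)Oc1cc(OC)ccc1C(=O)C2(O)[C@@H]1[C@H]2[C@H](CC[C@@]2(C)O)C1(C)C
F3 | step 11 | 10-ketone with hydrogen at C11, the δ-hydroxy ketone (mixture at C11) | CC(C)=CCc1cc2c(cc1OC)Oc1cc(OC)ccc1C(=O)C2[C@@H]1[C@H]2[C@H](CC[C@@]2(C)O)C1(C)C
F4 | step 10 | diene, 14 with both C=O groups replaced by C=CH2 | COc1ccc(C=C)c(Oc2cc(OC)c(CC=C(C)C)cc2C(=C)[C@@H]3[C@H]4[C@H](CC[C@@]4(C)O)C3(C)C)c1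
F5 | step 12 | bisphenol, 15 with both methyl ethers cleaved | CC(C)=CCc1cc2c(cc1O)Oc1cc(O)ccc1C=C2[C@@H]1[C@H]2[C@H](CC[C@@]2(C)O)C1(C)C
F6 | step 12 | bis(tert-butyldimethylsilyl) ether of F5 | CC(C)=CCc1cc2c(cc1O[Si](C)(C)C(C)(C)C)Oc1cc(O[Si](C)(C)C(C)(C)C)ccc1C=C2[C@@H]1[C@H]2[C@H](CC[C@@]2(C)O)C1(C)C
F7 | step 12 | bis(tert-butyldimethylsilyl) ether of the target | CC(C)=CCc1cc2c(cc1O[Si](C)(C)C(C)(C)C)Oc1cc(O[Si](C)(C)C(C)(C)C)ccc1C1=C2[C@@H]2[C@H]3[C@H](CC[C@@]3(C)O1)C2(C)C
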